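**Retrosynthetic overview**

- The target comes from its 3,9-bis(silyl) ether by desilylation. That ether comes from one oxidative cascade on a (3R,4R)-2'-hydroxyisoflavan-4-ol whose ring D still carries an open (Z)-3-hydroxy-3-methylbut-1-enyl chain on C8; the cascade makes the dimethylpyran and ring C (O11–C11a).
- Enabling feature: in ring D the pyran oxygen sits on C8, para to O11 on C10a, and the pyran carbon C4' sits on C7, ortho to C8. Ring D is therefore a masked p-hydroquinone, and the pyran is the dienone–phenol 1,2-shift product of a five-membered 2,5-dihydrofuran spiro-fused at C8 of a cyclohexa-2,5-dienone whose carbonyl carbon is C10a (the later O11 carbon).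
- The isoflavanol comes from an isoflavone by Ru transfer hydrogenation with dynamic kinetic resolution (sets C6a). The isoflavone comes from Suzuki coupling of a 3-iodochromone (rings A/B) with a ring-D boronate (C6a–C6b bond).
- The ring-D boronate comes from 5-bromo-2,4-dihydroxybenzaldehyde: an aromatic Claisen rearrangement brings in the C10 prenyl group and frees the C10a OH, and Still–Gennari olefination/MeMgBr builds the Z chain on C8. The iodochromone comes from 5-bromo-2,4-dihydroxyacetophenone by Stille prenylation, enaminone formation and iodocyclisation.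
- Ring order: A and D are bought as benzene rings; ring B (step 4); temporary spiro-dihydrofuran, its expansion to the pyran with re-aromatisation of ring D, then ring C (all in step 14).

Key step: step 14

Remark: pterocarpan numbering is used (ring A C1–C4a, O5, C6, C6a, ring D C6b–C10a, O11, C11a, C11b; pyran atoms O1', C2', C3', C4'); the given SMILES corresponds to (6aR,11aR), and starting materials 1 and 6 are taken to be catalogue compounds.

**Route**

Step 1
Reactants: 1 1-(5-bromo-2,4-dihydroxyphenyl)ethan-1-one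
Product: 2 1-[5-bromo-2-hydroxy-4-(triisopropylsilyloxy)phenyl]ethan-1-one
Conditions: TIPSCl, imidazole, DMF, 0 °C to rt
Reagents that add atoms: chlorotriisopropylsilane, CC(C)[Si](Cl)(C(C)C)C(C)C
Why: O-silylation; the 2-OH is held in a hydrogen bond to the acetyl group, so the free and more acidic 4-OH should be silylated selectively.

Step 2
Reactants: 2 aryl bromide
Product: 3 1-[2-hydroxy-5-(3-methylbut-2-en-1-yl)-4-(triisopropylsilyloxy)phenyl]ethan-1-one
Conditions: prenylSnBu3, Pd(PPh3)4 (cat.), LiCl, DMF, 95 °C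
Reagents that add atoms: tributyl(3-methylbut-2-en-1-yl)stannane, CCCC[Sn](CCCC)(CCCC)CC=C(C)C
Why: Stille coupling of the aryl bromide; the prenylstannane should transfer its CH2 terminus and so give the linear prenyl group at the later C2.

Step 3
Reactants: 3 prenylated acetophenone
Product: 4 (E)-3-(dimethylamino)-1-[2-hydroxy-5-(3-methylbut-2-en-1-yl)-4-(triisopropylsilyloxy)phenyl]prop-2-en-1-one
Conditions: DMF-DMA, toluene, 85 °C
Reagents that add atoms: N,N-dimethylformamide dimethyl acetal, COC(OC)N(C)C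
Why: Condensation of the methyl ketone with the amide acetal to the enaminone, the standard chromone precursor; the chelated 2-OH should not be methylated.

Step 4
Reactants: 4 enaminone
Product: 5 3-iodo-6-(3-methylbut-2-en-1-yl)-7-(triisopropylsilyloxy)-4H-chromen-4-one
Conditions: I2, CHCl3, rt
Reagents that add atoms: iodine, II
Why: Iodine-mediated cyclisation of a 2-hydroxyaryl enaminone (α-iodination, 6-endo O-addition, loss of dimethylamine) closes ring B as the 3-iodochromone; the prenyl alkene has no free neighbouring OH to trap an iodonium ion.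

Step 5
Reactants: 6 5-bromo-2,4-dihydroxybenzaldehyde
Product: 7 5-bromo-2-hydroxy-4-[(2-methylbut-3-yn-2-yl)oxy]benzaldehyde
Conditions: 3-chloro-3-methylbut-1-yne, K2CO3, KI, CuI (cat.), acetone, 55 °C
Reagents that add atoms: 3-chloro-3-methylbut-1-yne, CC(C)(Cl)C#C
Why: Copper-assisted O-alkylation of a phenol with the tertiary propargyl chloride; the non-chelated, more acidic 4-OH (the later O11) should react alone.

Step 6
Reactants: 7 propargyl ether
Product: 8 5-bromo-4-[(2-methylbut-3-yn-2-yl)oxy]-2-(triisopropylsilyloxy)benzaldehyde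
Conditions: TIPSOTf, 2,6-lutidine, CH2Cl2, 0 °C
Reagents that add atoms: triisopropylsilyl trifluoromethanesulfonate, CC(C)[Si](OS(=O)(=O)C(F)(F)F)(C(C)C)C(C)C
Why: Silylation of the chelated, hindered 2-OH with the silyl triflate; this oxygen (later on C9) stays blocked to the end so that the Z chain ortho to it cannot close the angular chromene.

Step 7
Reactants: 8 silylated propargyl ether
Product: 9 5-bromo-4-[(2-methylbut-3-en-2-yl)oxy]-2-(triisopropylsilyloxy)benzaldehyde
Conditions: H2 (1 atm), Lindlar catalyst, quinoline, EtOAc, rt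
Reagents that add atoms: none
Why: Lindlar semihydrogenation of the terminal alkyne to the vinyl group gives the 1,1-dimethylallyl ether; aryl bromide and aldehyde are not reduced under these conditions.

Step 8
Reactants: 9 aldehyde
Product: 10 methyl (Z)-3-{5-bromo-4-[(2-methylbut-3-en-2-yl)oxy]-2-(triisopropylsilyloxy)phenyl}prop-2-enoate
Conditions: (CF3CH2O)2P(O)CH2CO2Me, KHMDS, 18-crown-6, THF, −78 °C
Reagents that add atoms: methyl bis(2,2,2-trifluoroethyl)phosphonoacetate, COC(=O)CP(=O)(OCC(F)(F)F)OCC(F)(F)F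
Why: Still–Gennari olefination; fast, irreversible elimination from the kinetic adduct of the electron-poor phosphonate should give the Z enoate needed for the later five-membered ring.

Step 9
Reactants: 10 Z enoate
Product: 11 (Z)-4-{5-bromo-4-[(2-methylbut-3-en-2-yl)oxy]-2-(triisopropylsilyloxy)phenyl}-2-methylbut-3-en-2-ol
Conditions: MeMgBr (excess), THF, −78 to 0 °C; aq. NH4Cl
Reagents that add atoms: methylmagnesium bromide, C[Mg]Br
Why: Double 1,2-addition of the Grignard reagent to the ester gives the tertiary carbinol with the Z alkene retained; cold quench keeps the hindered aryl silyl ether from migrating to the alkoxide.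

Step 10
Reactants: 11 1,1-dimethylallyl aryl ether
Product: 13 6-bromo-4-[(Z)-3-hydroxy-3-methylbut-1-en-1-yl]-2-(3-methylbut-2-en-1-yl)-3-(triisopropylsilyloxy)phenol, via Claisen dienone 12 (not isolated)
Conditions: toluene, BHT, 110 °C, sealed tube
Reagents that add atoms: none
Why: Aromatic Claisen rearrangement; one ortho position carries Br, so the [3,3] shift should deliver the allyl unit, inverted to linear prenyl, to the carbon between the two oxygens (C10), and tautomerisation of 12 frees the phenol that becomes O11.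

Step 11
Reactants: 13 bromophenol
Product: 14 4-[(Z)-3-hydroxy-3-methylbut-1-en-1-yl]-2-(3-methylbut-2-en-1-yl)-6-(4,4,5,5-tetramethyl-1,3,2-dioxaborolan-2-yl)-3-(triisopropylsilyloxy)phenol
Conditions: B2pin2, Pd(dppf)Cl2 (cat.), KOAc, dioxane, 85 °C
Reagents that add atoms: bis(pinacolato)diboron, CC1(C)OB(OC1(C)C)B1OC(C)(C)C(C)(C)O1
Why: Miyaura borylation of the aryl bromide; the weak acetate base should tolerate the free phenol, the tertiary alcohol and the silyl ether.

Step 12
Reactants: 5 3-iodochromone; 14 ring-D boronate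
Product: 15 3-{2-hydroxy-5-[(Z)-3-hydroxy-3-methylbut-1-en-1-yl]-3-(3-methylbut-2-en-1-yl)-4-(triisopropylsilyloxy)phenyl}-6-(3-methylbut-2-en-1-yl)-7-(triisopropylsilyloxy)-4H-chromen-4-one
Conditions: Pd(dppf)Cl2 (cat.), K3PO4, dioxane/H2O (10:1), 55 °C
Reagents that add atoms: none
Why: Suzuki–Miyaura coupling of a 3-iodochromone with an arylboronate, the standard isoflavone synthesis, forms the C6a–C6b bond; the reactive vinylic iodide allows mild base and temperature.

Step 13
Reactants: 15 isoflavone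
Product: 17 (3R,4R)-3-{2-hydroxy-5-[(Z)-3-hydroxy-3-methylbut-1-en-1-yl]-3-(3-methylbut-2-en-1-yl)-4-(triisopropylsilyloxy)phenyl}-6-(3-methylbut-2-en-1-yl)-7-(triisopropylsilyloxy)chroman-4-ol, via racemising isoflavanone 16 (not isolated)
Conditions: RuCl(p-cymene)[(R,R)-TsDPEN] (cat.), HCO2H/Et3N (1:1, amine-rich), EtOAc, 40 °C
Reagents that add atoms: none
Why: Noyori–Ikariya transfer hydrogenation of an isoflavone: 1,4-reduction gives 16, whose C3 epimerises under the amine while the (R,R) catalyst reduces the carbonyl from one face (4R expected by analogy with aryl ketones) and only the epimer leading to the cis alcohol reacts fast, so C3 (later C6a) is set as R by dynamic kinetic resolution.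

Step 14
Reactants: 17 cis-2'-hydroxyisoflavan-4-ol
Product: 20 (6aR,11aR)-3,9-bis-O-(triisopropylsilyl)lespecyrtin E3, via spiro dienone 18 (not isolated), via chromenyl isoflavanol 19 (not isolated)
Conditions: PhI(OAc)2 (1.05 equiv), CH2Cl2, −20 °C; then CF3CO2H, −20 to 0 °C
Reagents that add atoms: none
Why: PhI(OAc)2 oxidises the only free phenol (C10a–OH) to a phenoxonium ion, which the tertiary side-chain hydroxyl traps at the para carbon C8 (5-exo-trig spiro-etherification, the known oxidative dearomatisation of 4-(3-hydroxyalkyl)phenols) to give dienone 18 with a 2,5-dihydrofuran spiro-fused at C8. Acid then triggers a dienone–phenol rearrangement: the ring vinyl carbon C4' shifts from C8 to C7 while O1' stays on C8 and stabilises the charge, so the five-membered ring expands to the 2,2-dimethyl-2H-pyran and loss of H7 re-aromatises ring D (closest precedent: acid-induced 1,2-carbon shifts of 1-oxa- and 1-azaspiro[4.5]dienones to chromans, coumarins and quinolinones). The C10a oxygen, a phenol again in 19, captures the C11a benzylic cation formed by ionisation of the 4-OH and stabilised by the para silyloxy group of ring A (5-exo-trig closure of ring C, the standard acid cyclisation of 2'-hydroxyisoflavan-4-ols); capture of that cation by the dienone oxygen before the shift would lead to the same product. C6a is carried over from 17, and C11a is set by the strain of a trans-fused 6/5 system, so only the cis (6aR,11aR) fusion should form whatever the C4 configuration. The step needs carbon and not oxygen migration (favoured because the oxygen left behind stabilises the cation at C8), migration to C7 and not C9 (a shift to the silyloxy-bearing C9 cannot end in proton loss and is reversible), and oxidation of ring D only (ring A has no free phenol). Both epimers of the spiro centre in 18 converge on 20.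

Step 15
Reactants: 20 bis(silyl) ether
Product: 21 lespecyrtin E3
Conditions: TBAF, THF, 0 °C; aq. NH4Cl
Reagents that add atoms: none
Why: Fluoride cleavage of the two aryl silyl ethers under non-acidic conditions, which should leave the prenyl groups, the chromene and the benzylic C11a–O11 bond untouched.

**Compound list**

1 | 1-(5-bromo-2,4-dihydroxyphenyl)ethan-1-one | CC(=O)c1cc(Br)c(O)cc1O | starting material
2 | 1-[5-bromo-2-hydroxy-4-(triisopropylsilyloxy)phenyl]ethan-1-one | CC(=O)c1cc(Br)c(O[Si](C(C)C)(C(C)C)C(C)C)cc1O | intermediate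
3 | 1-[2-hydroxy-5-(3-methylbut-2-en-1-yl)-4-(triisopropylsilyloxy)phenyl]ethan-1-one | CC(=O)c1cc(CC=C(C)C)c(O[Si](C(C)C)(C(C)C)C(C)C)cc1O | intermediate
4 | (E)-3-(dimethylamino)-1-[2-hydroxy-5-(3-methylbut-2-en-1-yl)-4-(triisopropylsilyloxy)phenyl]prop-2-en-1-one | CN(C)/C=C/C(=O)c1cc(CC=C(C)C)c(O[Si](C(C)C)(C(C)C)C(C)C)cc1O | intermediate
5 | 3-iodo-6-(3-methylbut-2-en-1-yl)-7-(triisopropylsilyloxy)-4H-chromen-4-one | CC(C)=CCc1cc2c(cc1O[Si](C(C)C)(C(C)C)C(C)C)occ(I)c2=O | intermediate
6 | 5-bromo-2,4-dihydroxybenzaldehyde | O=Cc1cc(Br)c(O)cc1O | starting material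
7 | 5-bromo-2-hydroxy-4-[(2-methylbut-3-yn-2-yl)oxy]benzaldehyde | O=Cc1cc(Br)c(OC(C)(C)C#C)cc1O | intermediate
8 | 5-bromo-4-[(2-methylbut-3-yn-2-yl)oxy]-2-(triisopropylsilyloxy)benzaldehyde | O=Cc1cc(Br)c(OC(C)(C)C#C)cc1O[Si](C(C)C)(C(C)C)C(C)C | intermediate
9 | 5-bromo-4-[(2-methylbut-3-en-2-yl)oxy]-2-(triisopropylsilyloxy)benzaldehyde | O=Cc1cc(Br)c(OC(C)(C)C=C)cc1O[Si](C(C)C)(C(C)C)C(C)C | intermediate
10 | methyl (Z)-3-{5-bromo-4-[(2-methylbut-3-en-2-yl)oxy]-2-(triisopropylsilyloxy)phenyl}prop-2-enoate | COC(=O)/C=C\c1cc(Br)c(OC(C)(C)C=C)cc1O[Si](C(C)C)(C(C)C)C(C)C | intermediate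
11 | (Z)-4-{5-bromo-4-[(2-methylbut-3-en-2-yl)oxy]-2-(triisopropylsilyloxy)phenyl}-2-methylbut-3-en-2-ol | CC(C)(O)/C=C\c1cc(Br)c(OC(C)(C)C=C)cc1O[Si](C(C)C)(C(C)C)C(C)C | intermediate
12 | 2-bromo-4-[(Z)-3-hydroxy-3-methylbut-1-en-1-yl]-6-(3-methylbut-2-en-1-yl)-5-(triisopropylsilyloxy)cyclohexa-2,4-dien-1-one (Claisen dienone, racemic at C6) | O=C1C(Br)=CC(/C=C\C(C)(C)O)=C(O[Si](C(C)C)(C(C)C)C(C)C)C1CC=C(C)C | intermediate
13 | 6-bromo-4-[(Z)-3-hydroxy-3-methylbut-1-en-1-yl]-2-(3-methylbut-2-en-1-yl)-3-(triisopropylsilyloxy)phenol | CC(C)(O)/C=C\c1cc(Br)c(O)c(CC=C(C)C)c1O[Si](C(C)C)(C(C)C)C(C)C | intermediate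
14 | 4-[(Z)-3-hydroxy-3-methylbut-1-en-1-yl]-2-(3-methylbut-2-en-1-yl)-6-(4,4,5,5-tetramethyl-1,3,2-dioxaborolan-2-yl)-3-(triisopropylsilyloxy)phenol | CC(C)(O)/C=C\c1cc(B2OC(C)(C)C(C)(C)O2)c(O)c(CC=C(C)C)c1O[Si](C(C)C)(C(C)C)C(C)C | intermediate
15 | 3-{2-hydroxy-5-[(Z)-3-hydroxy-3-methylbut-1-en-1-yl]-3-(3-methylbut-2-en-1-yl)-4-(triisopropylsilyloxy)phenyl}-6-(3-methylbut-2-en-1-yl)-7-(triisopropylsilyloxy)-4H-chromen-4-one | CC(C)=CCc1cc2c(cc1O[Si](C(C)C)(C(C)C)C(C)C)occ(-c1cc(/C=C\C(C)(C)O)c(O[Si](C(C)C)(C(C)C)C(C)C)c(CC=C(C)C)c1O)c2=O | intermediate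
16 | 3-{2-hydroxy-5-[(Z)-3-hydroxy-3-methylbut-1-en-1-yl]-3-(3-methylbut-2-en-1-yl)-4-(triisopropylsilyloxy)phenyl}-6-(3-methylbut-2-en-1-yl)-7-(triisopropylsilyloxy)chroman-4-one (C3 epimerising) | CC(C)=CCc1cc2c(cc1O[Si](C(C)C)(C(C)C)C(C)C)OCC(c1cc(/C=C\C(C)(C)O)c(O[Si](C(C)C)(C(C)C)C(C)C)c(CC=C(C)C)c1O)C2=O | intermediate
17 | (3R,4R)-3-{2-hydroxy-5-[(Z)-3-hydroxy-3-methylbut-1-en-1-yl]-3-(3-methylbut-2-en-1-yl)-4-(triisopropylsilyloxy)phenyl}-6-(3-methylbut-2-en-1-yl)-7-(triisopropylsilyloxy)chroman-4-ol | CC(C)=CCc1cc2c(cc1O[Si](C(C)C)(C(C)C)C(C)C)OC[C@@H](c1cc(/C=C\C(C)(C)O)c(O[Si](C(C)C)(C(C)C)C(C)C)c(CC=C(C)C)c1O)[C@H]2O | intermediate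
18 | (3R,4R)-3-[2,2-dimethyl-7-(3-methylbut-2-en-1-yl)-8-oxo-6-(triisopropylsilyloxy)-1-oxaspiro[4.5]deca-3,6,9-trien-9-yl]-6-(3-methylbut-2-en-1-yl)-7-(triisopropylsilyloxy)chroman-4-ol (both spiro epimers) | CC(C)=CCc1cc2c(cc1O[Si](C(C)C)(C(C)C)C(C)C)OC[C@@H](C1=CC3(C=CC(C)(C)O3)C(O[Si](C(C)C)(C(C)C)C(C)C)=C(CC=C(C)C)C1=O)[C@H]2O | intermediate
19 | (3R,4R)-3-[6-hydroxy-2,2-dimethyl-7-(3-methylbut-2-en-1-yl)-8-(triisopropylsilyloxy)-2H-chromen-5-yl]-6-(3-methylbut-2-en-1-yl)-7-(triisopropylsilyloxy)chroman-4-ol | CC(C)=CCc1cc2c(cc1O[Si](C(C)C)(C(C)C)C(C)C)OC[C@@H](c1c3C=CC(C)(C)Oc3c(O[Si](C(C)C)(C(C)C)C(C)C)c(CC=C(C)C)c1O)[C@H]2O | intermediate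
20 | (6aR,11aR)-3,9-bis-O-(triisopropylsilyl)lespecyrtin E3 | CC(C)=CCc1cc2c(cc1O[Si](C(C)C)(C(C)C)C(C)C)OC[C@H]1c3c4c(c(O[Si](C(C)C)(C(C)C)C(C)C)c(CC=C(C)C)c3O[C@@H]21)OC(C)(C)C=C4 | intermediate
21 | lespecyrtin E3, (6aR,11aR)-3,9-dihydroxy-2,10-diprenylpterocarpan with a 2,2-dimethyl-2H-pyran fused at C7–C8 (O on C8) | CC(C)=CCc1cc2c(cc1O)OC[C@H]1c3c4c(c(O)c(CC=C(C)C)c3O[C@@H]21)OC(C)(C)C=C4 | target

**Step count and risks**

Total steps: 15 (steps 1–4 for the iodochromone, 5–11 for the ring-D boronate, 12–15 after the union). Longest linear sequence: 11 steps (compound 6 to compound 21, steps 5–15).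

Step 14 is the riskiest. After the oxidation, ionisation of the C4 carbinol may outrun the 1,2-shift. The C11a cation then has no phenol to close onto and may lose the proton at C6a to give an isoflav-3-ene, which erases the C6a configuration. Oxygen instead of carbon migration, or acid cleavage of the allylic spiro ether, would lead to isomeric or open-chain products. The fallback uses the same known reactions in another order and sets out from isoflavone 15, which has no ionisable carbinol. PhI(OAc)2 in CH2Cl2 should give the spiro dienone isoflavone F1, and CF3CO2H should rearrange it to the 2'-hydroxy pyrano-isoflavone F2. Transfer hydrogenation as in step 13, through the isoflavanone F3, then gives compound 19 as an isolated cis-isoflavan-4-ol in which O11 is already a free phenol. Its mild acid cyclisation (BF3·OEt2, CH2Cl2, 0 °C) returns to the route at compound 20.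

Step 11 is the second risk. Borylation of the free, electron-rich bromophenol may end in protodebromination or in catalyst sequestration by the phenoxide, and the ortho-hydroxy boronate may protodeboronate in step 12. The fallback reverses the polarity of the coupling and sets out from compounds 5 and 13. Pd-catalysed stannylation of 5 with hexamethylditin (Pd(PPh3)4, dioxane, 90 °C) should give the 3-(trimethylstannyl)chromone F4. Stille coupling of F4 with bromophenol 13 (Pd(PtBu3)2, CuI, DMF, 60 °C; neutral, free phenol tolerated) returns to the route at isoflavone 15 and bypasses boronate 14.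

Step 13 is the third risk. The conjugate reduction of the hindered isoflavone by the ruthenium hydride may stall, or carbonyl reduction may outrun C3 epimerisation, so that cis/trans mixtures of low enantiomeric purity form. The fallback separates the two reductions and sets out from 15. Stoichiometric 1,4-reduction with L-Selectride (THF, −78 °C) gives isoflavanone 16 as an isolated racemate. Its dynamic kinetic resolution is then run as a ketone transfer hydrogenation with a tethered catalyst ((R,R)-Ts-DENEB, HCO2H/Et3N) and returns to the route at 17. This fallback makes no compound outside the list (F0).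

**Further compounds**

F1 | step 14 | 3-[2,2-dimethyl-7-(3-methylbut-2-en-1-yl)-8-oxo-6-(triisopropylsilyloxy)-1-oxaspiro[4.5]deca-3,6,9-trien-9-yl]-6-(3-methylbut-2-en-1-yl)-7-(triisopropylsilyloxy)-4H-chromen-4-one (racemic spiro centre) | CC(C)=CCc1cc2c(cc1O[Si](C(C)C)(C(C)C)C(C)C)occ(C1=CC3(C=CC(C)(C)O3)C(O[Si](C(C)C)(C(C)C)C(C)C)=C(CC=C(C)C)C1=O)c2=O
F2 | step 14 | 3-[6-hydroxy-2,2-dimethyl-7-(3-methylbut-2-en-1-yl)-8-(triisopropylsilyloxy)-2H-chromen-5-yl]-6-(3-methylbut-2-en-1-yl)-7-(triisopropylsilyloxy)-4H-chromen-4-one | CC(C)=CCc1cc2c(cc1O[Si](C(C)C)(C(C)C)C(C)C)occ(-c1c3C=CC(C)(C)Oc3c(O[Si](C(C)C)(C(C)C)C(C)C)c(CC=C(C)C)c1O)c2=O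
F3 | step 14 | 3-[6-hydroxy-2,2-dimethyl-7-(3-methylbut-2-en-1-yl)-8-(triisopropylsilyloxy)-2H-chromen-5-yl]-6-(3-methylbut-2-en-1-yl)-7-(triisopropylsilyloxy)chroman-4-one (C3 epimerising) | CC(C)=CCc1cc2c(cc1O[Si](C(C)C)(C(C)C)C(C)C)OCC(c1c3C=CC(C)(C)Oc3c(O[Si](C(C)C)(C(C)C)C(C)C)c(CC=C(C)C)c1O)C2=O
F4 | step 11 | 6-(3-methylbut-2-en-1-yl)-7-(triisopropylsilyloxy)-3-(trimethylstannyl)-4H-chromen-4-one | CC(C)=CCc1cc2c(cc1O[Si](C(C)C)(C(C)C)C(C)C)occ([Sn](C)(C)C)c2=O
F0 | step 13 | none | none
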